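**Plan**

1. Retrosynthesis: once the two ring B benzyl ethers are put back, ring A is cut at C8–C8a and C4a–C5. This leaves a 3-aryl-5-bromo-4-pyranone (rings C and B) and a 1-methoxy-1,3-bis(silyloxy)diene that carries the side chain.
2. Enabling feature: ring A bears oxygen on C5 and C7 and the 3-hydroxy-3-methylbutyl chain on C8, directly beside C8a. C5–C6–C7–C8 with the chain are therefore the four carbons of a γ-alkylated acetoacetate, and the C4a–C8a edge is the C5=C6 double bond of a 4-pyranone.
3. Further cuts: the C3–C1' biaryl bond (Suzuki–Miyaura coupling on 3,5-dibromo-4-pyranone) and the bond from C8 to the first chain carbon (γ-alkylation of the acetoacetate dianion).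
4. Forward order: ring C is bought as 4-pyranone and dibrominated, ring B is attached, the chain is joined to acetoacetate and the keto ester is silylated twice, ring A is annulated last with aromatisation, and hydrogenolysis frees ring B.
5. Stereochemistry: the target has no stereocentre. The 3Z geometry of the diene (kinetic γ-deprotonation) and the transient centres of the cycloadduct are erased on aromatisation.

Key step: step 9

Remark: 4-bromo-2-methylbutan-2-ol is taken as a catalogue compound, and the tertiary alcohol is carried as its triethylsilyl ether because the free δ-hydroxy-β-keto ester would close to a cyclic hemiketal.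

**Route**

Step 1
Reactants: 1 4H-pyran-4-one
Product: 2 3,5-dibromo-4H-pyran-4-one
Conditions: Br2 (2.2 equiv), CH2Cl2, 0 → 20 °C; then Et3N (2.5 equiv), 0 °C
Reagents that add atoms: bromine, BrBr
Why: Halogenation–dehydrohalogenation of a vinylogous ester, in which bromine adds to each enol-ether double bond and Et3N removes HBr by E1cB, should leave bromine on both α-carbons (C3 and C5).

Step 2
Reactants: 3 4-bromobenzene-1,3-diol
Product: 4 2,4-bis(benzyloxy)-1-bromobenzene
Conditions: BnBr (2.3 equiv), K2CO3, DMF, 60 °C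
Reagents that add atoms: benzyl bromide, BrCc1ccccc1
Why: Williamson ether synthesis on both phenols gives benzyl ethers, which withstand Me3SiOTf, amine base and dilute acid and leave at the end by hydrogenolysis.

Step 3
Reactants: 4 2,4-bis(benzyloxy)-1-bromobenzene
Product: 5 2-[2,4-bis(benzyloxy)phenyl]-4,4,5,5-tetramethyl-1,3,2-dioxaborolane
Conditions: B2pin2 (1.2 equiv), Pd(dppf)Cl2 (3 mol%), KOAc, 1,4-dioxane, 90 °C
Reagents that add atoms: bis(pinacolato)diboron, CC1(C)OB(OC1(C)C)B1OC(C)(C)C(C)(C)O1
Why: Miyaura borylation of the aryl bromide avoids an ortho-benzyloxy aryllithium and gives a boronate that can be stored.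

Step 4
Reactants: 2 3,5-dibromo-4H-pyran-4-one (3 equiv); 5 2-[2,4-bis(benzyloxy)phenyl]-4,4,5,5-tetramethyl-1,3,2-dioxaborolane
Product: 6 3-[2,4-bis(benzyloxy)phenyl]-5-bromo-4H-pyran-4-one
Conditions: Pd(PPh3)4 (5 mol%), CsF (2.5 equiv), 1,2-dimethoxyethane, 80 °C; excess 2 recovered
Reagents that add atoms: none
Why: Suzuki–Miyaura coupling at one of the two equivalent C–Br bonds should stop at the mono stage because the dibromide is in excess, and fluoride activation of the boronate replaces the aqueous base that can open a 4-pyranone.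

Step 5
Reactants: 7 4-bromo-2-methylbutan-2-ol
Product: 8 [(4-bromo-2-methylbutan-2-yl)oxy]triethylsilane
Conditions: Et3SiOTf (1.2 equiv), 2,6-lutidine (1.5 equiv), CH2Cl2, −78 → 0 °C
Reagents that add atoms: triethylsilyl trifluoromethanesulfonate, CC[Si](CC)(CC)OS(=O)(=O)C(F)(F)F
Why: Silyl triflate and lutidine silylate the hindered tertiary alcohol, so that it neither quenches the dianion of step 6 nor closes onto the ketone afterwards.

Step 6
Reactants: 9 methyl 3-oxobutanoate (methyl acetoacetate); 8 [(4-bromo-2-methylbutan-2-yl)oxy]triethylsilane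
Product: 11 methyl 7-methyl-3-oxo-7-(triethylsilyloxy)octanoate, via acetoacetate dianion 10 (not isolated)
Conditions: NaH (1.1 equiv), THF, 0 °C; n-BuLi (1.05 equiv), 0 °C; 8 (0.9 equiv), 0 → 20 °C; aq NH4Cl
Reagents that add atoms: none
Why: γ-Alkylation of the acetoacetate dianion, in which the more basic terminal carbanion displaces the primary bromide by SN2, forms the C4–C5 bond of the keto ester (C8 to the first chain carbon of the target).

Step 7
Reactants: 11 methyl 7-methyl-3-oxo-7-(triethylsilyloxy)octanoate
Product: 12 methyl 7-methyl-7-(triethylsilyloxy)-3-(trimethylsilyloxy)oct-2-enoate (2E/2Z mixture, used as such)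
Conditions: Me3SiCl (1.5 equiv), Et3N (1.6 equiv), toluene, 20 °C
Reagents that add atoms: chlorotrimethylsilane, C[Si](C)(C)Cl
Why: Soft enolisation and O-silylation of the β-keto ester is the first half of the standard two-stage preparation of 1,3-bis(silyloxy)dienes.

Step 8
Reactants: 12 methyl 7-methyl-7-(triethylsilyloxy)-3-(trimethylsilyloxy)oct-2-enoate
Product: 14 (3Z)-1-methoxy-7-methyl-7-(triethylsilyloxy)-1,3-bis(trimethylsilyloxy)octa-1,3-diene, via lithium dienolate 13 (not isolated)
Conditions: LiN(i-Pr)2 (1.2 equiv), THF, −78 °C; Me3SiCl (1.3 equiv), −78 → 20 °C; used crude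
Reagents that add atoms: chlorotrimethylsilane, C[Si](C)(C)Cl
Why: Kinetic γ-deprotonation of the silyloxy enoate and O-silylation of the ester enolate should give the bis(silyloxy)diene with the chain trans to C2 on the new C3=C4 bond (3Z), as is usual for 4-alkyl dienes of this type.

Step 9
Reactants: 6 3-[2,4-bis(benzyloxy)phenyl]-5-bromo-4H-pyran-4-one; 14 (3Z)-1-methoxy-7-methyl-7-(triethylsilyloxy)-1,3-bis(trimethylsilyloxy)octa-1,3-diene
Product: 17 3-[2,4-bis(benzyloxy)phenyl]-5,7-dihydroxy-8-(3-hydroxy-3-methylbutyl)-4H-chromen-4-one, via silyloxypyrylium triflate 15 (not isolated), via cis-fused bromo cycloadduct 16 (not isolated)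
Conditions: Me3SiOTf (1.2 equiv), CH2Cl2, 20 °C, 1 h; 14 (1.5 equiv), −78 → 20 °C; DBU (3 equiv), 0 → 20 °C; then 1 M HCl, THF–MeOH, 20 °C
Reagents that add atoms: none
Why: Proposed new method: Me3SiOTf converts pyranone 6 into the 4-silyloxypyrylium triflate 15, the γ-carbon (C4) of diene 14 adds to its C6 in a Mukaiyama–Michael step (future C8–C8a bond), and the bromo silyl enol ether left in the pyran then attacks the O-silylated ester carbon of the side chain (future C4a–C5 bond) in a 6-(enolexo)-exo-trig Claisen-type closure, so that ring A arises by a stepwise, formal Diels–Alder addition across C5=C6 and the cis-fused adduct 16 results. The closest known reactions are the Diels–Alder reactions of 1-alkoxy-1,3-bis(silyloxy)dienes with bromoquinones, in which the substituted diene terminus bonds to the halogen-free carbon and HBr is lost on aromatisation, and the silyl-triflate-mediated Michael–Michael annulations of silyloxydienes onto C2–C3 of 4-silyloxybenzopyrylium salts. DBU then removes HBr across C4a–C8a while the ring is still silylated (no enolisable C8–H, which holds back retro-oxa-Michael opening of ring C), the mixed ketal at C5 collapses with loss of MeOSiMe3 and the ring enolises to the aromatic 5,7-dioxygenated pattern, after which dilute HCl cleaves the aryl silyl ethers and the tertiary triethylsilyl ether. The four stereocentres of 16 (C4a, C5, C8, C8a) are transient and vanish on aromatisation, so no stereocontrol is needed. The selectivity that is needed is regiochemical: attack at C6 and not at C2 should be secured by the inductive pull of bromine and by the twisted ortho-benzyloxyaryl group that screens C2, and only the bromine-bearing double bond can reach the aromatic oxidation level by loss of HX. The chain is fixed on C8 by the way the partners are polarised (nucleophilic γ-carbon and electrophilic ketene-acetal carbon of the diene against electrophilic C6 and nucleophilic C5 of the bromoenone), not by telling two phenols apart.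

Step 10
Reactants: 17 3-[2,4-bis(benzyloxy)phenyl]-5,7-dihydroxy-8-(3-hydroxy-3-methylbutyl)-4H-chromen-4-one
Product: 18 3-(2,4-dihydroxyphenyl)-5,7-dihydroxy-8-(3-hydroxy-3-methylbutyl)-4H-chromen-4-one (2,3-dehydrokievitone hydrate)
Conditions: H2 (1 atm), 10% Pd/C, EtOAc–MeOH, 20 °C
Reagents that add atoms: none
Why: Hydrogenolysis of the two aryl benzyl ethers should be much faster than reduction of the push-pull C2=C3 bond of the isoflavone and leaves the tertiary alcohol untouched.

**Compound list**

1 | 4H-pyran-4-one | O=c1ccocc1 | starting material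
2 | 3,5-dibromo-4H-pyran-4-one | O=c1c(Br)cocc1Br | intermediate
3 | 4-bromobenzene-1,3-diol | Oc1ccc(Br)c(O)c1 | starting material
4 | 2,4-bis(benzyloxy)-1-bromobenzene | Brc1ccc(OCc2ccccc2)cc1OCc1ccccc1 | intermediate
5 | 2-[2,4-bis(benzyloxy)phenyl]-4,4,5,5-tetramethyl-1,3,2-dioxaborolane | CC1(C)OB(OC1(C)C)c1ccc(OCc2ccccc2)cc1OCc1ccccc1 | intermediate
6 | 3-[2,4-bis(benzyloxy)phenyl]-5-bromo-4H-pyran-4-one | O=c1c(Br)cocc1-c1ccc(OCc2ccccc2)cc1OCc1ccccc1 | intermediate
7 | 4-bromo-2-methylbutan-2-ol | CC(C)(O)CCBr | starting material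
8 | [(4-bromo-2-methylbutan-2-yl)oxy]triethylsilane | CC[Si](CC)(CC)OC(C)(C)CCBr | intermediate
9 | methyl 3-oxobutanoate (methyl acetoacetate) | COC(=O)CC(C)=O | starting material
10 | sodium lithium dianion of methyl acetoacetate (formed in the flask, not isolated) | [Na+].[Li+].COC([O-])=CC(=C)[O-] | intermediate
11 | methyl 7-methyl-3-oxo-7-(triethylsilyloxy)octanoate | COC(=O)CC(=O)CCCC(C)(C)O[Si](CC)(CC)CC | intermediate
12 | methyl 7-methyl-7-(triethylsilyloxy)-3-(trimethylsilyloxy)oct-2-enoate (2E/2Z mixture, geometry immaterial) | COC(=O)C=C(CCCC(C)(C)O[Si](CC)(CC)CC)O[Si](C)(C)C | intermediate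
13 | lithium (3Z)-1-methoxy-7-methyl-7-(triethylsilyloxy)-3-(trimethylsilyloxy)octa-1,3-dien-1-olate (formed in the flask, not isolated) | [Li+].COC([O-])=C/C(O[Si](C)(C)C)=C/CCC(C)(C)O[Si](CC)(CC)CC | intermediate
14 | (3Z)-1-methoxy-7-methyl-7-(triethylsilyloxy)-1,3-bis(trimethylsilyloxy)octa-1,3-diene (ketene acetal geometry immaterial) | COC(O[Si](C)(C)C)=C/C(O[Si](C)(C)C)=C/CCC(C)(C)O[Si](CC)(CC)CC | intermediate
15 | 3-[2,4-bis(benzyloxy)phenyl]-5-bromo-4-(trimethylsilyloxy)pyrylium trifluoromethanesulfonate (formed in the flask, not isolated) | C[Si](C)(C)Oc1c(Br)c[o+]cc1-c1ccc(OCc2ccccc2)cc1OCc1ccccc1.[O-]S(=O)(=O)C(F)(F)F | intermediate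
16 | 3-[2,4-bis(benzyloxy)phenyl]-4a-bromo-5-methoxy-8-[3-methyl-3-(triethylsilyloxy)butyl]-5,7-bis(trimethylsilyloxy)-4a,5,8,8a-tetrahydro-4H-chromen-4-one, cis ring fusion (H-8a and Br-4a on the same face), racemic, C5 and C8 unassigned (formed in the flask, not isolated) | COC1(O[Si](C)(C)C)C=C(O[Si](C)(C)C)C(CCC(C)(C)O[Si](CC)(CC)CC)[C@@H]2OC=C(c3ccc(OCc4ccccc4)cc3OCc3ccccc3)C(=O)[C@]12Br | intermediate
17 | 3-[2,4-bis(benzyloxy)phenyl]-5,7-dihydroxy-8-(3-hydroxy-3-methylbutyl)-4H-chromen-4-one | CC(C)(O)CCc1c(O)cc(O)c2c(=O)c(-c3ccc(OCc4ccccc4)cc3OCc3ccccc3)coc12 | intermediate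
18 | 3-(2,4-dihydroxyphenyl)-5,7-dihydroxy-8-(3-hydroxy-3-methylbutyl)-4H-chromen-4-one (2,3-dehydrokievitone hydrate) | CC(C)(O)CCc1c(O)cc(O)c2c(=O)c(-c3ccc(O)cc3O)coc12 | target

**Step count and risks**

Total step count: 10. Longest linear sequence: 6 steps (7 → 8 → 11 → 12 → 14 → 17 → 18; steps 5 to 10).

Steps most likely to fail:

1. Step 9 (proposed new method). Two processes may go wrong.
   - After the Michael step, transfer of the silyl group from the silylated ester to triflate may outrun ring closure, so that only an open-chain adduct with a pendant β-keto ester forms.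
   - In the aromatisation, the C8a hydrogen is not α to a carbonyl and lies cis to bromine. Loss of HBr may therefore be overtaken by halophilic debromination or by retro-oxa-Michael opening of ring C, both of which end in a ring A without the C8a oxygen.

   Fallback with known chemistry, setting out from boronate 5 and returning to the route at the target 18: ring A is taken from commercial 1-(2,4,6-trihydroxyphenyl)ethanone. C-Prenylation (1-bromo-3-methylbut-2-ene, DBU, THF) should give 1-[2,4,6-trihydroxy-3-(3-methylbut-2-en-1-yl)phenyl]ethanone F1. Benzylation (BnBr, K2CO3, acetone) of the 4-hydroxyl and of the less hindered 6-hydroxyl should give 1-[4,6-bis(benzyloxy)-2-hydroxy-3-(3-methylbut-2-en-1-yl)phenyl]ethanone F2, in which the free, hydrogen-bonded hydroxyl sits beside the chain. Mukaiyama hydration (Co(acac)2, PhSiH3, O2, i-PrOH) should give 1-[4,6-bis(benzyloxy)-2-hydroxy-3-(3-hydroxy-3-methylbutyl)phenyl]ethanone F3. Condensation with N,N-dimethylformamide dimethyl acetal should give (2E)-1-[4,6-bis(benzyloxy)-2-hydroxy-3-(3-hydroxy-3-methylbutyl)phenyl]-3-(dimethylamino)prop-2-en-1-one F4. Iodine-induced cyclisation (I2, CHCl3) should give 5,7-bis(benzyloxy)-8-(3-hydroxy-3-methylbutyl)-3-iodo-4H-chromen-4-one F5. Suzuki–Miyaura coupling with 5 (Pd(PPh3)4, aq Na2CO3, 1,2-dimethoxyethane, 80 °C) should give 3-[2,4-bis(benzyloxy)phenyl]-5,7-bis(benzyloxy)-8-(3-hydroxy-3-methylbutyl)-4H-chromen-4-one F6. Hydrogenolysis under the conditions of step 10 should then give 18. In this variant the C8 placement rests on the selective benzylation and not on the construction of the ring.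

2. Step 4. The second C–Br bond may couple as well (double arylation), or the base may open the pyranone ring, so that the mono-aryl bromide is formed inefficiently.

   Fallback, setting out from 1 and returning at 6: monobromination (Br2, 1 equiv, CH2Cl2; then Et3N) should give 3-bromo-4H-pyran-4-one F7. α-Iodination of the remaining enone carbon (ICl, CH2Cl2; then Et3N) should give 3-bromo-5-iodo-4H-pyran-4-one F8. Suzuki–Miyaura coupling with 5 (Pd(PPh3)4, CsF, 1,2-dimethoxyethane, 40 °C) should then take place at the C–I bond only, because zerovalent palladium inserts into C–I far faster than into C–Br, and gives 6 without a statistical mixture.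

3. Step 6. The strongly basic dianion may eliminate HBr from bromide 8 (E2) or react too slowly at the chain carbon, so that acetoacetate is recovered and the keto ester forms in low conversion.

   Fallback, setting out from 9 (through dianion 10) and returning at 11: the dianion is alkylated with the more reactive allylic halide 1-bromo-3-methylbut-2-ene, which should give methyl 7-methyl-3-oxooct-6-enoate F9. Mukaiyama hydration (Co(acac)2, PhSiH3, O2, i-PrOH) should give methyl 7-hydroxy-7-methyl-3-oxooctanoate F10, which equilibrates with its cyclic hemiketal and is silylated at once (Et3SiOTf, 2,6-lutidine, CH2Cl2; mild acidic work-up to cleave the enol silyl ether) to give 11.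

Further compounds
F1 | step 9 | 1-[2,4,6-trihydroxy-3-(3-methylbut-2-en-1-yl)phenyl]ethanone | CC(=O)c1c(O)cc(O)c(CC=C(C)C)c1O
F2 | step 9 | 1-[4,6-bis(benzyloxy)-2-hydroxy-3-(3-methylbut-2-en-1-yl)phenyl]ethanone | CC(=O)c1c(OCc2ccccc2)cc(OCc2ccccc2)c(CC=C(C)C)c1O
F3 | step 9 | 1-[4,6-bis(benzyloxy)-2-hydroxy-3-(3-hydroxy-3-methylbutyl)phenyl]ethanone | CC(=O)c1c(OCc2ccccc2)cc(OCc2ccccc2)c(CCC(C)(C)O)c1O
F4 | step 9 | (2E)-1-[4,6-bis(benzyloxy)-2-hydroxy-3-(3-hydroxy-3-methylbutyl)phenyl]-3-(dimethylamino)prop-2-en-1-one | CN(C)/C=C/C(=O)c1c(OCc2ccccc2)cc(OCc2ccccc2)c(CCC(C)(C)O)c1O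
F5 | step 9 | 5,7-bis(benzyloxy)-8-(3-hydroxy-3-methylbutyl)-3-iodo-4H-chromen-4-one | CC(C)(O)CCc1c(OCc2ccccc2)cc(OCc2ccccc2)c2c(=O)c(I)coc12
F6 | step 9 | 3-[2,4-bis(benzyloxy)phenyl]-5,7-bis(benzyloxy)-8-(3-hydroxy-3-methylbutyl)-4H-chromen-4-one | CC(C)(O)CCc1c(OCc2ccccc2)cc(OCc2ccccc2)c2c(=O)c(-c3ccc(OCc4ccccc4)cc3OCc3ccccc3)coc12
F7 | step 4 | 3-bromo-4H-pyran-4-one | O=c1ccocc1Br
F8 | step 4 | 3-bromo-5-iodo-4H-pyran-4-one | O=c1c(Br)cocc1I
F9 | step 6 | methyl 7-methyl-3-oxooct-6-enoate | COC(=O)CC(=O)CCC=C(C)C
F10 | step 6 | methyl 7-hydroxy-7-methyl-3-oxooctanoate | COC(=O)CC(=O)CCCC(C)(C)O
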